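**Retrosynthetic overview**
- Target ⇐ desilylation and C2 angeloylation of a ring 1,2,3-triol that already carries the C4 ester, made by hydroxyl-directed syn-dihydroxylation of a Δ2-cyclohexene; both angelates come from one preformed mixed anhydride.
- C4–O ⇐ SeO2 allylic hydroxylation of the cyclised diene, then esterification with the separately made lactone acid (convergent).
- Cyclohexane ring ⇐ C1–C6 closure of an open-chain (2Z,6E)-farnesal-type enal by intramolecular carbonyl-ene reaction: the bisabolyl-type closure with loss of a C14 hydrogen, setting C1, C6 and the 7(14)-methylene in one step.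
- Enal ⇐ neryl acetate (SeO2) plus an aldol with 3-hydroxy-3-methylbutan-2-one; C8 from the aldol, C10 from a CBS reduction.
- δ-Lactone ⇐ lactonisation of an open-chain dihydroxy ester (from Sharpless epoxide plus methyl cuprate), then enolate ethylation. Ring order: lactone first (step 4), cyclohexane second (step 16).

Conventions: Ang = (2Z)-2-methylbut-2-enoyl; TBS = tert-butyldimethylsilyl; TES = triethylsilyl; farnesane/bisabolane numbering (C1 = ring carbinol next to C6; C6 carries the C7(=C14)–C11 chain; C15 = ring methyl).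

Assumption: the (R,R)-bisphosphoramide in step 9 is taken to give Re-face attack on the enal (8R); if the sense is opposite, its enantiomer is used and nothing else changes.

**Fragment 1: lactone acid 10**

Step 1
Reactants: 1 2-methylbut-3-en-2-ol; 2 triethyl orthoacetate
Product: 4 ethyl 5-methylhex-4-enoate, via mixed ketene acetal 3 (not isolated)
Conditions: EtCO2H (cat.), 140 °C, EtOH distilled off
Reagents that add atoms: none
Why: Johnson–Claisen orthoester rearrangement, in which the ketene acetal 3 undergoes a chair [3,3] shift to the γ,δ-unsaturated ester; no stereocentre is formed.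

Step 2
Reactants: 4 ethyl 5-methylhex-4-enoate
Product: 5 ethyl (4E)-6-hydroxy-5-methylhex-4-enoate
Conditions: SeO2 (0.2 equiv), t-BuOOH, CH2Cl2, rt
Reagents that add atoms: selenium dioxide (catalytic oxygen carrier) O=[Se]=O; tert-butyl hydroperoxide CC(C)(C)OO
Why: SeO2/t-BuOOH allylic hydroxylation (ene reaction then [2,3] shift) oxidises only the methyl trans to the chain, giving the (E)-2-methylallylic alcohol.

Step 3
Reactants: 5 ethyl (4E)-6-hydroxy-5-methylhex-4-enoate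
Product: 6 ethyl 3-[(2R,3R)-3-(hydroxymethyl)-3-methyloxiran-2-yl]propanoate
Conditions: Ti(OiPr)4 (10 mol %), D-(−)-diisopropyl tartrate, t-BuOOH, 4 Å MS, CH2Cl2, −20 °C
Reagents that add atoms: tert-butyl hydroperoxide CC(C)(C)OO
Why: Sharpless asymmetric epoxidation, in which the D-(−)-tartrate gives the (2R,3R)-oxirane of an (E)-2-methylallylic alcohol (the L-(+)-tartrate gives the 2S,3S series), fixing the future C2' of the acid.

Step 4
Reactants: 6 ethyl 3-[(2R,3R)-3-(hydroxymethyl)-3-methyloxiran-2-yl]propanoate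
Product: 8 (5S,6S)-6-(hydroxymethyl)-5,6-dimethyloxan-2-one, via dihydroxy ester 7 (not isolated)
Conditions: Me2CuLi (from MeLi, CuI; 3 equiv), Et2O, −40 to 0 °C; aq. NH4Cl; then TsOH (cat.), CH2Cl2, rt
Reagents that add atoms: lithium dimethylcuprate Me2CuLi [Li+].C[Cu-]C
Why: SN2 epoxide opening by the cuprate at the less substituted oxirane carbon with inversion sets the C3' methyl centre, and the tertiary hydroxyl of 7 then closes the δ-lactone by acid-catalysed lactonisation of the open-chain hydroxy ester, the way the hydroxy diacid is thought to lactonise in nature.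

Step 5
Reactants: 8 (5S,6S)-6-(hydroxymethyl)-5,6-dimethyloxan-2-one
Product: 9 (2S,3S)-2,3-dimethyl-6-oxooxane-2-carboxylic acid
Conditions: TEMPO (10 mol %), NaClO2, NaOCl (cat.), MeCN/phosphate buffer pH 6.7, 35 °C
Reagents that add atoms: sodium chlorite NaClO2 [Na+].[O-]Cl=O
Why: TEMPO/chlorite oxidation of the primary alcohol to the acid at buffered pH leaves the lactone and both stereocentres untouched.

Step 6
Reactants: 9 (2S,3S)-2,3-dimethyl-6-oxooxane-2-carboxylic acid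
Product: 10 (2S,3S,5S)-5-ethyl-2,3-dimethyl-6-oxooxane-2-carboxylic acid
Conditions: LiN(iPr)2 (2.3 equiv), THF/DMPU, −78 °C; EtI, −78 to −40 °C; 1 M HCl
Reagents that add atoms: iodoethane CCI
Why: kinetic enolate alkylation of the carboxylate/lactone-enolate dianion (C5' is the only enolisable position), where ethyl iodide enters axially on the face of the axial C3'–H with the C3' methyl equatorial, i.e. trans to that methyl, giving 5S.

**Main line, with the enol silane (step 8) and the angeloyl donor (step 12) made on the side**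

Step 7
Reactants: 11 neryl acetate [(2Z)-3,7-dimethylocta-2,6-dien-1-yl acetate]
Product: 12 (2Z,6E)-3,7-dimethyl-8-oxoocta-2,6-dien-1-yl acetate
Conditions: SeO2 (1.2 equiv), 95% EtOH, reflux
Reagents that add atoms: selenium dioxide O=[Se]=O
Why: SeO2 allylic oxidation attacks the terminal trisubstituted olefin at its (E)-methyl and carries it to the enal, while the 2,3-olefin is deactivated by the allylic acetate.

Step 8
Reactants: 13 3-hydroxy-3-methylbutan-2-one
Product: 14 triethyl{[2-methyl-3-(triethylsilyloxy)but-3-en-2-yl]oxy}silane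
Conditions: TESOTf (2.3 equiv), Et3N, CH2Cl2, 0 °C to rt
Reagents that add atoms: triethylsilyl trifluoromethanesulfonate CC[Si](CC)(CC)OS(=O)(=O)C(F)(F)F
Why: silyl triflate/amine silylation of the tertiary alcohol and enol silylation of the methyl ketone on its only enolisable side.

Step 9
Reactants: 12 (2Z,6E)-3,7-dimethyl-8-oxoocta-2,6-dien-1-yl acetate; 14 triethyl{[2-methyl-3-(triethylsilyloxy)but-3-en-2-yl]oxy}silane
Product: 15 (2Z,6E,8R)-1-acetoxy-8-hydroxy-11-(triethylsilyloxy)-3,7,11-trimethyldodeca-2,6-dien-10-one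
Conditions: SiCl4 (1.5 equiv), (R,R)-bisphosphoramide catalyst (pentane-1,5-diyl-linked bis[N-methyl phosphoramide of N,N′-dimethyl-1,1′-binaphthyl-2,2′-diamine], 5 mol %), iPr2NEt (0.2 equiv), CH2Cl2, −78 °C; aq. KF/NaHCO3
Reagents that add atoms: none
Why: Lewis-base-activated SiCl4 Mukaiyama aldol addition of a methyl-ketone enol silane to an (E)-2-methyl enal, where catalyst-controlled Re-face attack sets 8R.

Step 10
Reactants: 15 (2Z,6E,8R)-1-acetoxy-8-hydroxy-11-(triethylsilyloxy)-3,7,11-trimethyldodeca-2,6-dien-10-one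
Product: 16 (2Z,6E,8R)-1-acetoxy-8-(tert-butyldimethylsilyloxy)-11-(triethylsilyloxy)-3,7,11-trimethyldodeca-2,6-dien-10-one
Conditions: TBSOTf, 2,6-lutidine, CH2Cl2, −78 °C
Reagents that add atoms: tert-butyldimethylsilyl trifluoromethanesulfonate CC(C)(C)[Si](C)(C)OS(=O)(=O)C(F)(F)F
Why: silyl ether formation at low temperature masks the C8 hydroxyl before the C10 hydroxyl exists, so the two secondary alcohols never need to be told apart.

Step 11
Reactants: 16 (2Z,6E,8R)-1-acetoxy-8-(tert-butyldimethylsilyloxy)-11-(triethylsilyloxy)-3,7,11-trimethyldodeca-2,6-dien-10-one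
Product: 17 (2Z,6E,8R,10S)-1-acetoxy-8-(tert-butyldimethylsilyloxy)-11-(triethylsilyloxy)-3,7,11-trimethyldodeca-2,6-dien-10-ol
Conditions: (R)-2-methyl-CBS-oxazaborolidine (0.5 equiv), catecholborane, toluene, −78 to −40 °C; MeOH
Reagents that add atoms: none
Why: Corey–Bakshi–Shibata reduction, with the tertiary silyloxy carbon as the large group and the CH2 as the small group, so the (R)-catalyst gives 10S; catecholborane leaves the olefins and the acetate alone.

Step 12
Reactants: 18 angelic acid [(2Z)-2-methylbut-2-enoic acid]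
Product: 19 angelic 2,4,6-trichlorobenzoic anhydride
Conditions: 2,4,6-trichlorobenzoyl chloride (1.0 equiv), Et3N (1.05 equiv), toluene, rt; filter off Et3N·HCl under Ar, concentrate, keep as a toluene stock solution at −20 °C
Reagents that add atoms: 2,4,6-trichlorobenzoyl chloride O=C(Cl)c1c(Cl)cc(Cl)cc1Cl
Why: mixed-anhydride formation (the first half of a Yamaguchi esterification) by acylation of triethylammonium angelate with the hindered aroyl chloride, where the absence of any nucleophilic catalyst keeps the (Z)-olefin from isomerising to the tiglate; no stereocentre is formed and one batch serves steps 13 and 21.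

Step 13
Reactants: 17 (2Z,6E,8R,10S)-1-acetoxy-8-(tert-butyldimethylsilyloxy)-11-(triethylsilyloxy)-3,7,11-trimethyldodeca-2,6-dien-10-ol; 19 angelic 2,4,6-trichlorobenzoic anhydride
Product: 20 (2Z,6E,8R,10S)-1-acetoxy-10-angeloyloxy-8-(tert-butyldimethylsilyloxy)-11-(triethylsilyloxy)-3,7,11-trimethyldodeca-2,6-diene
Conditions: 19 (3 equiv), Et3N (1 equiv), toluene, 80 °C
Reagents that add atoms: none
Why: Yamaguchi-type esterification with the preformed mixed anhydride and no DMAP, in which the only free hydroxyl attacks the less hindered angeloyl carbonyl with retention at C10 and the (Z)-geometry of the angelate is kept.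

Step 14
Reactants: 20 (2Z,6E,8R,10S)-1-acetoxy-10-angeloyloxy-8-(tert-butyldimethylsilyloxy)-11-(triethylsilyloxy)-3,7,11-trimethyldodeca-2,6-diene
Product: 21 (2Z,6E,8R,10S)-10-angeloyloxy-8-(tert-butyldimethylsilyloxy)-11-(triethylsilyloxy)-3,7,11-trimethyldodeca-2,6-dien-1-ol
Conditions: K2CO3 (0.3 equiv), MeOH, 0 °C
Reagents that add atoms: none
Why: base-catalysed transesterification removes the unhindered primary allylic acetate far faster than the hindered conjugated angelate on a neopentyl-type secondary carbon.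

Step 15
Reactants: 21 (2Z,6E,8R,10S)-10-angeloyloxy-8-(tert-butyldimethylsilyloxy)-11-(triethylsilyloxy)-3,7,11-trimethyldodeca-2,6-dien-1-ol
Product: 22 (2Z,6E,8R,10S)-10-angeloyloxy-8-(tert-butyldimethylsilyloxy)-11-(triethylsilyloxy)-3,7,11-trimethyldodeca-2,6-dienal
Conditions: MnO2 (activated, excess), CH2Cl2, rt, dark
Reagents that add atoms: none
Why: neutral MnO2 allylic oxidation gives the (2Z)-enal without Z-to-E isomerisation, as for nerol to neral.

Step 16
Reactants: 22 (2Z,6E,8R,10S)-10-angeloyloxy-8-(tert-butyldimethylsilyloxy)-11-(triethylsilyloxy)-3,7,11-trimethyldodeca-2,6-dienal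
Product: 24 (1R,6R,8R,10S)-10-angeloyloxy-8-(tert-butyldimethylsilyloxy)-1,11-bis(triethylsilyloxy)bisabola-2,7(14)-diene, via chloro(methyl)aluminium alkoxide 23 (not isolated)
Conditions: Me2AlCl (1.5 equiv), CH2Cl2, −78 to −40 °C; then TESOTf, 2,6-lutidine, −40 to 0 °C
Reagents that add atoms: triethylsilyl trifluoromethanesulfonate CC[Si](CC)(CC)OS(=O)(=O)C(F)(F)F
Why: Proposed new method: a Lewis-acid-promoted intramolecular carbonyl-ene (Prins-type) closure of C1 onto the 6,7-olefin, the laboratory counterpart of the C1–C6 closure to the bisabolyl cation with loss of a C14 proton; in the closed chair-like transition state of the (6E)-olefin the only transferable hydrogen not deactivated by oxygen sits on C14 (syn to the tether) and can reach the carbonyl oxygen only when C1–O is pseudoaxial, so the 7(14)-methylene and the 1,6-cis relationship arise together, while C1 adds to the olefin face anti to C9 with the C8–O bond in the olefin plane (8R gives 6R), and methane loss leaves the non-acidic alkoxide 23 that is silylated in the same flask; the closest known reactions are the Me2AlCl- or ZnBr2-promoted citronellal-to-isopulegol and the acid-promoted neral-to-isopiperitenol ene cyclisations.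

Step 17
Reactants: 24 (1R,6R,8R,10S)-10-angeloyloxy-8-(tert-butyldimethylsilyloxy)-1,11-bis(triethylsilyloxy)bisabola-2,7(14)-diene
Product: 25 (1R,4S,6R,8R,10S)-10-angeloyloxy-8-(tert-butyldimethylsilyloxy)-1,11-bis(triethylsilyloxy)bisabola-2,7(14)-dien-4-ol
Conditions: SeO2 (0.5 equiv), t-BuOOH, CH2Cl2, 0 °C to rt
Reagents that add atoms: selenium dioxide (catalytic oxygen carrier) O=[Se]=O; tert-butyl hydroperoxide CC(C)(C)OO
Why: SeO2 allylic hydroxylation of the ring olefin at the ring CH2 next to its methyl-bearing carbon (as 1-methylcyclohexene gives 2-methylcyclohex-2-enol), where the ene step occurs on the face anti to the pseudoaxial C1 silyloxy group, removes the pseudoaxial C4–H on that face and the [2,3] shift returns oxygen to C4 on the same face (4S, trans to C1–O); the exocyclic olefin is slowed by its allylic OTBS.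

Step 18
Reactants: 25 (1R,4S,6R,8R,10S)-10-angeloyloxy-8-(tert-butyldimethylsilyloxy)-1,11-bis(triethylsilyloxy)bisabola-2,7(14)-dien-4-ol; 10 (2S,3S,5S)-5-ethyl-2,3-dimethyl-6-oxooxane-2-carboxylic acid
Product: 27 (1R,4S,6R,8R,10S)-10-angeloyloxy-8-(tert-butyldimethylsilyloxy)-1,11-bis(triethylsilyloxy)bisabola-2,7(14)-dien-4-yl (2S,3S,5S)-5-ethyl-2,3-dimethyl-6-oxooxane-2-carboxylate, via acid chloride 26 (not isolated)
Conditions: 10, (COCl)2, DMF (cat.), CH2Cl2, 0 °C to rt, evaporate; then 25, DMAP, Et3N, CH2Cl2, 0 to 35 °C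
Reagents that add atoms: none
Why: DMAP-catalysed acylation with the acid chloride of an α-quaternary acid (no α-hydrogen, so no epimerisation) esterifies the only free hydroxyl with retention at C4.

Step 19
Reactants: 27 (1R,4S,6R,8R,10S)-10-angeloyloxy-8-(tert-butyldimethylsilyloxy)-1,11-bis(triethylsilyloxy)bisabola-2,7(14)-dien-4-yl (2S,3S,5S)-5-ethyl-2,3-dimethyl-6-oxooxane-2-carboxylate
Product: 28 (1R,4S,6R,8R,10S)-10-angeloyloxy-8-(tert-butyldimethylsilyloxy)-1-hydroxy-11-(triethylsilyloxy)bisabola-2,7(14)-dien-4-yl (2S,3S,5S)-5-ethyl-2,3-dimethyl-6-oxooxane-2-carboxylate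
Conditions: PPTS (0.2 equiv), MeOH/CH2Cl2 1:1, 0 °C
Reagents that add atoms: none
Why: acid-catalysed methanolysis cleaves the secondary allylic TES ether selectively, the hindered tertiary TES and the TBS ether being much slower.

Step 20
Reactants: 28 (1R,4S,6R,8R,10S)-10-angeloyloxy-8-(tert-butyldimethylsilyloxy)-1-hydroxy-11-(triethylsilyloxy)bisabola-2,7(14)-dien-4-yl (2S,3S,5S)-5-ethyl-2,3-dimethyl-6-oxooxane-2-carboxylate
Product: 30 (1S,2S,3S,4S,6R,8R,10S)-10-angeloyloxy-8-(tert-butyldimethylsilyloxy)-1,2,3-trihydroxy-11-(triethylsilyloxy)bisabol-7(14)-en-4-yl (2S,3S,5S)-5-ethyl-2,3-dimethyl-6-oxooxane-2-carboxylate, via osmate ester 29 (not isolated)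
Conditions: OsO4 (1.05 equiv), TMEDA (1.1 equiv), CH2Cl2, −78 °C; then aq. Na2SO3, THF, 45 °C
Reagents that add atoms: osmium tetroxide OsO4 O=[Os](=O)(=O)=O
Why: Donohoe hydroxyl-directed dihydroxylation, in which OsO4·TMEDA hydrogen-bonded to the pseudoaxial C1–OH adds to the ring olefin syn to that hydroxyl and anti to the C4 ester, giving the all-cis 1,2,3-triol; the exocyclic olefin is only homoallylic to the directing group and shielded by OTBS, and the angelate is electron-poor.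

Step 21
Reactants: 30 (1S,2S,3S,4S,6R,8R,10S)-10-angeloyloxy-8-(tert-butyldimethylsilyloxy)-1,2,3-trihydroxy-11-(triethylsilyloxy)bisabol-7(14)-en-4-yl (2S,3S,5S)-5-ethyl-2,3-dimethyl-6-oxooxane-2-carboxylate; 19 angelic 2,4,6-trichlorobenzoic anhydride
Product: 32 (1S,2S,3R,4S,6R,8R,10S)-2,10-bis(angeloyloxy)-8-(tert-butyldimethylsilyloxy)-1,3-dihydroxy-11-(triethylsilyloxy)bisabol-7(14)-en-4-yl (2S,3S,5S)-5-ethyl-2,3-dimethyl-6-oxooxane-2-carboxylate, via dibutylstannylene acetal 31 (not isolated)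
Conditions: Bu2SnO (1.1 equiv), toluene, 80 °C, 4 Å MS; then 19 (1.2 equiv), toluene, 0 °C to rt
Reagents that add atoms: none
Why: stannylene-acetal-mediated regioselective acylation of a cis-1,2-diol at its equatorial oxygen (O2) by the preformed mixed anhydride, the axial C1–OH being hydrogen-bonded to the syn-axial C3–OH and the tertiary C3–OH being unreactive.

Step 22
Reactants: 32 (1S,2S,3R,4S,6R,8R,10S)-2,10-bis(angeloyloxy)-8-(tert-butyldimethylsilyloxy)-1,3-dihydroxy-11-(triethylsilyloxy)bisabol-7(14)-en-4-yl (2S,3S,5S)-5-ethyl-2,3-dimethyl-6-oxooxane-2-carboxylate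
Product: 33 CNP0148734.1 [(1S,2S,3R,4S,6R,8R,10S)-2,10-bis(angeloyloxy)-1,3,8,11-tetrahydroxybisabol-7(14)-en-4-yl (2S,3S,5S)-5-ethyl-2,3-dimethyl-6-oxooxane-2-carboxylate]
Conditions: HF·pyridine, pyridine, THF, 0 °C to rt
Reagents that add atoms: none
Why: fluoride-mediated desilylation under mildly acidic buffered conditions removes the TBS and TES ethers without ester cleavage, acyl migration or angelate isomerisation.

**Compound list**
1 | 2-methylbut-3-en-2-ol | C=CC(C)(C)O | starting material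
2 | triethyl orthoacetate | CCOC(C)(OCC)OCC | starting material
3 | mixed ketene acetal, 1-ethoxy-1-[(2-methylbut-3-en-2-yl)oxy]ethene | C=C(OCC)OC(C)(C)C=C | intermediate
4 | ethyl 5-methylhex-4-enoate | CCOC(=O)CCC=C(C)C | intermediate
5 | ethyl (4E)-6-hydroxy-5-methylhex-4-enoate | CCOC(=O)CC/C=C(\C)CO | intermediate
6 | ethyl 3-[(2R,3R)-3-(hydroxymethyl)-3-methyloxiran-2-yl]propanoate | OC[C@@]1(C)O[C@@H]1CCC(=O)OCC | intermediate
7 | ethyl (4S,5S)-5,6-dihydroxy-4,5-dimethylhexanoate | OC[C@@](C)(O)[C@@H](C)CCC(=O)OCC | intermediate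
8 | (5S,6S)-6-(hydroxymethyl)-5,6-dimethyloxan-2-one | OC[C@@]1(C)OC(=O)CC[C@@H]1C | intermediate
9 | (2S,3S)-2,3-dimethyl-6-oxooxane-2-carboxylic acid | OC(=O)[C@@]1(C)OC(=O)CC[C@@H]1C | intermediate
10 | (2S,3S,5S)-5-ethyl-2,3-dimethyl-6-oxooxane-2-carboxylic acid | OC(=O)[C@@]1(C)OC(=O)[C@@H](CC)C[C@@H]1C | intermediate
11 | neryl acetate | CC(=O)OC/C=C(/C)CCC=C(C)C | starting material
12 | (2Z,6E)-3,7-dimethyl-8-oxoocta-2,6-dien-1-yl acetate | CC(=O)OC/C=C(/C)CC/C=C(\C)C=O | intermediate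
13 | 3-hydroxy-3-methylbutan-2-one | CC(=O)C(C)(C)O | starting material
14 | triethyl{[2-methyl-3-(triethylsilyloxy)but-3-en-2-yl]oxy}silane | C=C(O[Si](CC)(CC)CC)C(C)(C)O[Si](CC)(CC)CC | intermediate
15 | (2Z,6E,8R)-1-acetoxy-8-hydroxy-11-(triethylsilyloxy)-3,7,11-trimethyldodeca-2,6-dien-10-one | CC(=O)OC/C=C(/C)CC/C=C(\C)[C@H](O)CC(=O)C(C)(C)O[Si](CC)(CC)CC | intermediate
16 | (2Z,6E,8R)-1-acetoxy-8-(tert-butyldimethylsilyloxy)-11-(triethylsilyloxy)-3,7,11-trimethyldodeca-2,6-dien-10-one | CC(=O)OC/C=C(/C)CC/C=C(\C)[C@H](O[Si](C)(C)C(C)(C)C)CC(=O)C(C)(C)O[Si](CC)(CC)CC | intermediate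
17 | (2Z,6E,8R,10S)-1-acetoxy-8-(tert-butyldimethylsilyloxy)-11-(triethylsilyloxy)-3,7,11-trimethyldodeca-2,6-dien-10-ol | CC(=O)OC/C=C(/C)CC/C=C(\C)[C@H](O[Si](C)(C)C(C)(C)C)C[C@H](O)C(C)(C)O[Si](CC)(CC)CC | intermediate
18 | angelic acid, (2Z)-2-methylbut-2-enoic acid | C/C=C(/C)C(=O)O | starting material
19 | angelic 2,4,6-trichlorobenzoic anhydride | C/C=C(/C)C(=O)OC(=O)c1c(Cl)cc(Cl)cc1Cl | intermediate
20 | (2Z,6E,8R,10S)-1-acetoxy-10-angeloyloxy-8-(tert-butyldimethylsilyloxy)-11-(triethylsilyloxy)-3,7,11-trimethyldodeca-2,6-diene | CC(=O)OC/C=C(/C)CC/C=C(\C)[C@H](O[Si](C)(C)C(C)(C)C)C[C@H](OC(=O)/C(C)=C\C)C(C)(C)O[Si](CC)(CC)CC | intermediate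
21 | (2Z,6E,8R,10S)-10-angeloyloxy-8-(tert-butyldimethylsilyloxy)-11-(triethylsilyloxy)-3,7,11-trimethyldodeca-2,6-dien-1-ol | OC/C=C(/C)CC/C=C(\C)[C@H](O[Si](C)(C)C(C)(C)C)C[C@H](OC(=O)/C(C)=C\C)C(C)(C)O[Si](CC)(CC)CC | intermediate
22 | (2Z,6E,8R,10S)-10-angeloyloxy-8-(tert-butyldimethylsilyloxy)-11-(triethylsilyloxy)-3,7,11-trimethyldodeca-2,6-dienal | O=C/C=C(/C)CC/C=C(\C)[C@H](O[Si](C)(C)C(C)(C)C)C[C@H](OC(=O)/C(C)=C\C)C(C)(C)O[Si](CC)(CC)CC | intermediate
23 | chloro(methyl)aluminium alkoxide of (1R,6R,8R,10S)-10-angeloyloxy-8-(tert-butyldimethylsilyloxy)-11-(triethylsilyloxy)bisabola-2,7(14)-dien-1-ol | C=C([C@H](O[Si](C)(C)C(C)(C)C)C[C@H](OC(=O)/C(C)=C\C)C(C)(C)O[Si](CC)(CC)CC)[C@H]1CCC(C)=C[C@H]1O[Al](C)Cl | intermediate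
24 | (1R,6R,8R,10S)-10-angeloyloxy-8-(tert-butyldimethylsilyloxy)-1,11-bis(triethylsilyloxy)bisabola-2,7(14)-diene | C=C([C@H](O[Si](C)(C)C(C)(C)C)C[C@H](OC(=O)/C(C)=C\C)C(C)(C)O[Si](CC)(CC)CC)[C@H]1CCC(C)=C[C@H]1O[Si](CC)(CC)CC | intermediate
25 | (1R,4S,6R,8R,10S)-10-angeloyloxy-8-(tert-butyldimethylsilyloxy)-1,11-bis(triethylsilyloxy)bisabola-2,7(14)-dien-4-ol | C=C([C@H](O[Si](C)(C)C(C)(C)C)C[C@H](OC(=O)/C(C)=C\C)C(C)(C)O[Si](CC)(CC)CC)[C@H]1C[C@H](O)C(C)=C[C@H]1O[Si](CC)(CC)CC | intermediate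
26 | (2S,3S,5S)-5-ethyl-2,3-dimethyl-6-oxooxane-2-carbonyl chloride | ClC(=O)[C@@]1(C)OC(=O)[C@@H](CC)C[C@@H]1C | intermediate
27 | (1R,4S,6R,8R,10S)-10-angeloyloxy-8-(tert-butyldimethylsilyloxy)-1,11-bis(triethylsilyloxy)bisabola-2,7(14)-dien-4-yl (2S,3S,5S)-5-ethyl-2,3-dimethyl-6-oxooxane-2-carboxylate | C=C([C@H](O[Si](C)(C)C(C)(C)C)C[C@H](OC(=O)/C(C)=C\C)C(C)(C)O[Si](CC)(CC)CC)[C@H]1C[C@H](OC(=O)[C@@]2(C)OC(=O)[C@@H](CC)C[C@@H]2C)C(C)=C[C@H]1O[Si](CC)(CC)CC | intermediate
28 | (1R,4S,6R,8R,10S)-10-angeloyloxy-8-(tert-butyldimethylsilyloxy)-1-hydroxy-11-(triethylsilyloxy)bisabola-2,7(14)-dien-4-yl (2S,3S,5S)-5-ethyl-2,3-dimethyl-6-oxooxane-2-carboxylate | C=C([C@H](O[Si](C)(C)C(C)(C)C)C[C@H](OC(=O)/C(C)=C\C)C(C)(C)O[Si](CC)(CC)CC)[C@H]1C[C@H](OC(=O)[C@@]2(C)OC(=O)[C@@H](CC)C[C@@H]2C)C(C)=C[C@H]1O | intermediate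
29 | cyclic 2,3-O-osmate ester of 30 as its TMEDA adduct | C=C([C@H](O[Si](C)(C)C(C)(C)C)C[C@H](OC(=O)/C(C)=C\C)C(C)(C)O[Si](CC)(CC)CC)[C@H]1C[C@H](OC(=O)[C@@]2(C)OC(=O)[C@@H](CC)C[C@@H]2C)[C@@]3(C)O[Os](=O)(=O)O[C@H]3[C@H]1O.CN(C)CCN(C)C | intermediate
30 | (1S,2S,3S,4S,6R,8R,10S)-10-angeloyloxy-8-(tert-butyldimethylsilyloxy)-1,2,3-trihydroxy-11-(triethylsilyloxy)bisabol-7(14)-en-4-yl (2S,3S,5S)-5-ethyl-2,3-dimethyl-6-oxooxane-2-carboxylate | C=C([C@H](O[Si](C)(C)C(C)(C)C)C[C@H](OC(=O)/C(C)=C\C)C(C)(C)O[Si](CC)(CC)CC)[C@H]1C[C@H](OC(=O)[C@@]2(C)OC(=O)[C@@H](CC)C[C@@H]2C)[C@@](C)(O)[C@@H](O)[C@H]1O | intermediate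
31 | 1,2-O-dibutylstannylene acetal of 30 | C=C([C@H](O[Si](C)(C)C(C)(C)C)C[C@H](OC(=O)/C(C)=C\C)C(C)(C)O[Si](CC)(CC)CC)[C@H]1C[C@H](OC(=O)[C@@]2(C)OC(=O)[C@@H](CC)C[C@@H]2C)[C@@](C)(O)[C@H]3O[Sn](CCCC)(CCCC)O[C@@H]13 | intermediate
32 | (1S,2S,3R,4S,6R,8R,10S)-2,10-bis(angeloyloxy)-8-(tert-butyldimethylsilyloxy)-1,3-dihydroxy-11-(triethylsilyloxy)bisabol-7(14)-en-4-yl (2S,3S,5S)-5-ethyl-2,3-dimethyl-6-oxooxane-2-carboxylate | C=C([C@H](O[Si](C)(C)C(C)(C)C)C[C@H](OC(=O)/C(C)=C\C)C(C)(C)O[Si](CC)(CC)CC)[C@H]1C[C@H](OC(=O)[C@@]2(C)OC(=O)[C@@H](CC)C[C@@H]2C)[C@@](C)(O)[C@@H](OC(=O)/C(C)=C\C)[C@H]1O | intermediate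
33 | CNP0148734.1, (1S,2S,3R,4S,6R,8R,10S)-2,10-bis(angeloyloxy)-1,3,8,11-tetrahydroxybisabol-7(14)-en-4-yl (2S,3S,5S)-5-ethyl-2,3-dimethyl-6-oxooxane-2-carboxylate | C=C([C@H](O)C[C@H](OC(=O)/C(C)=C\C)C(C)(C)O)[C@H]1C[C@H](OC(=O)[C@@]2(C)OC(=O)[C@@H](CC)C[C@@H]2C)[C@@](C)(O)[C@@H](OC(=O)/C(C)=C\C)[C@H]1O | target

**Step count and risks**

Total: 22 steps (6 to acid 10, 1 to enol silane 14, 1 to mixed anhydride 19, 14 in the main line). Longest linear sequence: 14 steps (11 to 33; steps 7, 9–11 and 13–22).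

Most likely to fail, first: step 16. The ene closure may give the 1,6-trans alcohol or a C1 mixture, or the allylic alcohol may not survive. The fallback sets out from 22 and gives up one-step control of C1 in favour of a redox correction. The ring is closed without silyl trapping (ZnBr2, toluene, 0 °C), and whatever ratio of the 1-epi (trans) alcohol F1 and the cis alcohol F2 forms is taken on. Dess–Martin periodinane/NaHCO3 oxidises both to the single enone F3. LiBH(s-Bu)3 at −78 °C then adds hydride to the face opposite the C6 side chain (1,2-reduction, the β-methyl blocks conjugate attack), giving only the cis alcohol F2. TESOTf/2,6-lutidine returns the material to the route at 24.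

Second: step 17. SeO2 may also attack the tertiary C6–H of the exocyclic olefin or the C15 methyl. The fallback sets out from 24 and builds the C4 oxygen by oxidation, reduction and inversion. CrO3·3,5-dimethylpyrazole (CH2Cl2, −20 °C) oxidises the ring CH2 to the 4-ketone (enone) F4; the tertiary C6 position cannot be carried to a ketone. NaBH4/CeCl3·7H2O gives, by axial hydride attack (as carvone gives cis-carveol), the equatorial 4-epi alcohol F5. A Mitsunobu esterification with acid 10 (PPh3, DIAD; the α-acyloxy acid is acidic enough) inverts C4 and comes back to the route at 27, so step 18 is bypassed.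

Third: step 21. The stannylene acylation may fall on O1 or give mixtures or acyl migration. The fallback sets out from 30 and replaces reagent-controlled selectivity by temporary protection. tBu2Si(OTf)2/2,6-lutidine ties the syn-diaxial C1 and C3 hydroxyls into the six-membered cyclic di-tert-butylsilylene F6, leaving the C2 hydroxyl as the only free one. Acylation with anhydride 19 gives the 2-O-angelate F7. The HF·pyridine treatment of step 22 then removes the silylene together with TBS and TES, so this fallback comes back to the route at 33.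

**Further compounds**
F1 | step 16 | (1S,6R,8R,10S)-10-angeloyloxy-8-(tert-butyldimethylsilyloxy)-11-(triethylsilyloxy)bisabola-2,7(14)-dien-1-ol (1-epi, trans alcohol) | C=C([C@H](O[Si](C)(C)C(C)(C)C)C[C@H](OC(=O)/C(C)=C\C)C(C)(C)O[Si](CC)(CC)CC)[C@H]1CCC(C)=C[C@@H]1O
F2 | step 16 | (1R,6R,8R,10S)-10-angeloyloxy-8-(tert-butyldimethylsilyloxy)-11-(triethylsilyloxy)bisabola-2,7(14)-dien-1-ol (cis alcohol) | C=C([C@H](O[Si](C)(C)C(C)(C)C)C[C@H](OC(=O)/C(C)=C\C)C(C)(C)O[Si](CC)(CC)CC)[C@H]1CCC(C)=C[C@H]1O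
F3 | step 16 | (6R,8R,10S)-10-angeloyloxy-8-(tert-butyldimethylsilyloxy)-11-(triethylsilyloxy)bisabola-2,7(14)-dien-1-one | C=C([C@H](O[Si](C)(C)C(C)(C)C)C[C@H](OC(=O)/C(C)=C\C)C(C)(C)O[Si](CC)(CC)CC)[C@H]1CCC(C)=CC1=O
F4 | step 17 | (1R,6R,8R,10S)-10-angeloyloxy-8-(tert-butyldimethylsilyloxy)-1,11-bis(triethylsilyloxy)bisabola-2,7(14)-dien-4-one | C=C([C@H](O[Si](C)(C)C(C)(C)C)C[C@H](OC(=O)/C(C)=C\C)C(C)(C)O[Si](CC)(CC)CC)[C@H]1CC(=O)C(C)=C[C@H]1O[Si](CC)(CC)CC
F5 | step 17 | (1R,4R,6R,8R,10S)-10-angeloyloxy-8-(tert-butyldimethylsilyloxy)-1,11-bis(triethylsilyloxy)bisabola-2,7(14)-dien-4-ol (4-epi alcohol) | C=C([C@H](O[Si](C)(C)C(C)(C)C)C[C@H](OC(=O)/C(C)=C\C)C(C)(C)O[Si](CC)(CC)CC)[C@H]1C[C@@H](O)C(C)=C[C@H]1O[Si](CC)(CC)CC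
F6 | step 21 | 1,3-O-(di-tert-butylsilylene) derivative of 30 | C=C([C@H](O[Si](C)(C)C(C)(C)C)C[C@H](OC(=O)/C(C)=C\C)C(C)(C)O[Si](CC)(CC)CC)[C@H]1C[C@H](OC(=O)[C@@]2(C)OC(=O)[C@@H](CC)C[C@@H]2C)[C@@]3(C)O[Si](C(C)(C)C)(C(C)(C)C)O[C@@H]1[C@@H]3O
F7 | step 21 | 2-O-angeloyl-1,3-O-(di-tert-butylsilylene) derivative of 30 | C=C([C@H](O[Si](C)(C)C(C)(C)C)C[C@H](OC(=O)/C(C)=C\C)C(C)(C)O[Si](CC)(CC)CC)[C@H]1C[C@H](OC(=O)[C@@]2(C)OC(=O)[C@@H](CC)C[C@@H]2C)[C@@]3(C)O[Si](C(C)(C)C)(C(C)(C)C)O[C@@H]1[C@@H]3OC(=O)/C(C)=C\C
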